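**Plan** (atoms are labelled C1–C15 by germacrane numbering: C6 carbinol, C7–C8 lactone fusion, C11–C13 methylene lactone, C15 the acyloxymethyl carbon)

- Retrosynthesis cuts, in order: the C15–O ester; C13 and the C6–H bond (C6 ketone); C7–C11 and O8–C12 (malonate on a C7–C8 epoxide); C8–C9 (retro anionic oxy-Cope, which restores the C1–C6 bond of a cyclohexenol); C6–ethynyl; C15–C4; and finally the dione ring (Claisen) and the C1–C2 bond (alkylation).
- Forward: the six-membered ring C1–C6 is made first as 4-isopropenylcyclohexane-1,3-dione. C15 is joined to C4 of its enol triflate by Stille coupling. Ethynyl addition at C6 and an acetylenic anionic oxy-Cope rearrangement then expand the six-membered ring to the ten-membered ring. The lactone ring is annulated last onto C7–C8.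
- Enabling feature: C4 is a carbonyl carbon of the 1,3-dione (the β-carbon of the C6 enone), so its triflate is a vinylogous acyl triflate; the six-membered ring holds C3 and C6 cis on C4=C5, which is the geometry the target needs.
- Stereochemistry: E-C1=C10 from the chair-like oxy-Cope of the trans-dialkenyl carbinol; Z-C7=C8 from peripheral protonation of the allenolate. C7/C8 come from catalytic asymmetric epoxidation of the achiral trienone, with inversion at C7 by malonate giving the trans lactone. C6 comes from a reagent-controlled CBS reduction. Everything before step 8 is racemic or achiral.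

Key step: step 5

Assumption: the BINOL enantiomer is taken to be the one that gives the (1S,10S)-epoxide in step 8.

Step 1
Reactants: 1 ethyl 3-methylbut-2-enoate; 2 2-(2-bromoethyl)-2-methyl-1,3-dioxolane
Product: 4 ethyl 5-oxo-2-(prop-1-en-2-yl)hexanoate (racemic), via ketal ester 3 (not isolated)
Conditions: LDA, THF–DMPU, −78 °C; 2, −78 °C → rt; then 1 M HCl, THF, rt
Reagents that add atoms: water, O
Why: γ-Deprotonation gives the extended dienolate, which alkylates at the α-carbon (deconjugative α-alkylation) and so places the isopropenyl group, and the acidic work-up hydrolyses the dioxolane; the stereocenter is racemic and is erased in step 7.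

Step 2
Reactants: 4 ethyl 5-oxo-2-(prop-1-en-2-yl)hexanoate
Product: 5 4-(prop-1-en-2-yl)cyclohexane-1,3-dione (racemic)
Conditions: LiHMDS (2.2 equiv), THF, −78 → 0 °C; then 1 M HCl
Reagents that add atoms: none
Why: Kinetic enolisation of the methyl ketone and intramolecular Claisen condensation onto the ester close the six-membered ring, and the dione is held as its stable enolate, which protects the isopropenyl group from moving into conjugation.

Step 3
Reactants: 5 4-(prop-1-en-2-yl)cyclohexane-1,3-dione
Product: 6 3-oxo-4-(prop-1-en-2-yl)cyclohex-1-en-1-yl trifluoromethanesulfonate (racemic)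
Conditions: Tf2O, pyridine, CH2Cl2, −78 °C
Reagents that add atoms: trifluoromethanesulfonic anhydride, O=S(=O)(OS(=O)(=O)C(F)(F)F)C(F)(F)F
Why: O-Sulfonylation of the vinylogous acid should favour the oxygen remote from the isopropenyl-bearing carbon, which keeps the carbonyl next to C1 (the future C6) and makes C4 the triflate carbon.

Step 4
Reactants: 7 (tributylstannyl)methanol
Product: 8 tributyl{[(4-methoxyphenyl)methoxy]methyl}stannane
Conditions: NaH, THF–DMF, 0 °C; 4-methoxybenzyl chloride, Bu4NI (cat.), rt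
Reagents that add atoms: 4-methoxybenzyl chloride, COc1ccc(CCl)cc1
Why: Williamson ether synthesis on the primary alkoxide gives the PMB-protected hydroxymethyl donor.

Step 5
Reactants: 6 3-oxo-4-(prop-1-en-2-yl)cyclohex-1-en-1-yl trifluoromethanesulfonate; 8 tributyl{[(4-methoxyphenyl)methoxy]methyl}stannane
Product: 9 3-{[(4-methoxyphenyl)methoxy]methyl}-6-(prop-1-en-2-yl)cyclohex-2-en-1-one (racemic)
Conditions: Pd(PPh3)4 (cat.), CuI (cat.), LiCl, 1,4-dioxane, 80 °C
Reagents that add atoms: none
Why: Zerovalent palladium inserts into the C4–O bond of the vinylogous acyl triflate, which the C6 carbonyl makes about as reactive as an acyl halide; the alkoxymethyl group is then transferred from tin to palladium (helped by CuI and chloride) and reductive elimination forms the C15–C4 bond. The closest known reaction type is the Stille coupling of enol triflates with (hydroxymethyl)- and (alkoxymethyl)tributylstannanes. No ring is closed and no stereocenter is formed. The step needs transfer of the α-oxygenated carbon in preference to butyl, which the α-oxygen secures, and bond formation at C4 only, which the position of the triflate fixes. It also needs the C3/C6-cis geometry of the new trisubstituted alkene, which the six-membered ring C1–C6 enforces and which is carried unchanged into the ten-membered ring. Removing the triflate here also matters for step 6, where an organomagnesium reagent would otherwise attack the vinylogous acyl triflate and fragment the ring; the isopropenyl stereocenter is racemic and is erased in step 7.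

Step 6
Reactants: 9 3-{[(4-methoxyphenyl)methoxy]methyl}-6-(prop-1-en-2-yl)cyclohex-2-en-1-one; 10 ethynylmagnesium bromide
Product: 11 rac-(1S,6S)-1-ethynyl-3-{[(4-methoxyphenyl)methoxy]methyl}-6-(prop-1-en-2-yl)cyclohex-2-en-1-ol (ethynyl trans to isopropenyl)
Conditions: CeCl3, THF, −78 °C; then aq. NH4Cl
Reagents that add atoms: none
Why: Cerium-mediated 1,2-addition suppresses enolisation, and attack anti to the neighbouring isopropenyl group should give the trans-dialkenyl carbinol (relative configuration only) that the chair-like rearrangement needs.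

Step 7
Reactants: 11 rac-(1S,6S)-1-ethynyl-3-{[(4-methoxyphenyl)methoxy]methyl}-6-(prop-1-en-2-yl)cyclohex-2-en-1-ol
Product: 13 (2Z,5E,9E)-9-{[(4-methoxyphenyl)methoxy]methyl}-5-methylcyclodeca-2,5,9-trien-1-one, via potassium allenolate 12 (not isolated)
Conditions: KHMDS (1.05 equiv), 18-crown-6, THF, 0 °C → rt; then AcOH, −78 °C
Reagents that add atoms: none
Why: Anionic oxy-Cope rearrangement (acetylenic variant) of the potassium alkoxide through a chair-like array with the isopropenyl group pseudo-equatorial breaks C1–C6 and forms C8–C9 and the E-C1=C10 bond, and the cyclic allenolate is protonated at C7 from the ring periphery to give the Z-enone; both stereocenters are destroyed, so 13 is achiral.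

Step 8
Reactants: 13 (2Z,5E,9E)-9-{[(4-methoxyphenyl)methoxy]methyl}-5-methylcyclodeca-2,5,9-trien-1-one
Product: 14 (1S,3E,7E,10S)-4-{[(4-methoxyphenyl)methoxy]methyl}-8-methyl-11-oxabicyclo[8.1.0]undeca-3,7-dien-2-one
Conditions: La(OiPr)3 (cat.), the appropriate enantiomer of BINOL (cat.), Ph3As=O (cat.), tert-butyl hydroperoxide (decane), 4 Å MS, THF, rt
Reagents that add atoms: tert-butyl hydroperoxide, CC(C)(C)OO
Why: In this lanthanum–BINOL-catalysed Weitz–Scheffer epoxidation the peroxide should add to the unhindered β-carbon C8 of the Z-enone and not to the β,β-disubstituted C4, the metal-bound peroxy enolate should close before bond rotation so that the cis-epoxide results, and the chiral complex selects one enantiotopic face and so sets C7 and C8.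

Step 9
Reactants: 14 (1S,3E,7E,10S)-4-{[(4-methoxyphenyl)methoxy]methyl}-8-methyl-11-oxabicyclo[8.1.0]undeca-3,7-dien-2-one; 15 diprop-2-en-1-yl propanedioate (diallyl malonate)
Product: 16 prop-2-en-1-yl (3aR,5E,9E,11aS)-6-{[(4-methoxyphenyl)methoxy]methyl}-10-methyl-2,4-dioxo-2,3,3a,4,7,8,11,11a-octahydrocyclodeca[b]furan-3-carboxylate (both C3 epimers)
Conditions: NaH, THF, 0 °C → rt; then aq. NH4Cl
Reagents that add atoms: none
Why: Proposed new method: the malonate anion should open the epoxide by SN2 attack at C7, the carbon activated by the adjacent C6 carbonyl in the way an α-halo ketone is, with inversion at C7, and the C8 alkoxide so released should close onto one allyl ester (5-exo-trig) to give the trans-fused lactone with C8 untouched, while reversible addition of malonate to the ketone leads nowhere; the closest known reaction types are the malonate–epoxide lactone annulation of simple epoxides and the α-selective opening of α,β-epoxy ketones by thiolates, azide and amines.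

Step 10
Reactants: 16 prop-2-en-1-yl (3aR,5E,9E,11aS)-6-{[(4-methoxyphenyl)methoxy]methyl}-10-methyl-2,4-dioxo-2,3,3a,4,7,8,11,11a-octahydrocyclodeca[b]furan-3-carboxylate
Product: 18 (3aR,5E,9E,11aS)-6-{[(4-methoxyphenyl)methoxy]methyl}-10-methyl-3-methylidene-3,3a,7,8,11,11a-hexahydrocyclodeca[b]furan-2,4-dione, via carboxylic acid 17 (not isolated)
Conditions: Pd(PPh3)4 (cat.), Et2NH, THF, rt; then 37% aq. HCHO, AcOH, NaOAc, 50 °C
Reagents that add atoms: formaldehyde, C=O
Why: Tsuji–Trost-type transfer of the allyl group to diethylamine frees the malonic half acid, whose Mannich reaction with formaldehyde followed by decarboxylative elimination (the classical methylenation of α-carboxy lactones) installs C13 without strong base, and the acidic buffer limits epimerisation at C7.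

Step 11
Reactants: 18 (3aR,5E,9E,11aS)-6-{[(4-methoxyphenyl)methoxy]methyl}-10-methyl-3-methylidene-3,3a,7,8,11,11a-hexahydrocyclodeca[b]furan-2,4-dione
Product: 19 (3aR,5E,9E,11aS)-6-(hydroxymethyl)-10-methyl-3-methylidene-3,3a,7,8,11,11a-hexahydrocyclodeca[b]furan-2,4-dione
Conditions: DDQ, CH2Cl2–pH 7 buffer, 0 °C
Reagents that add atoms: none
Why: Oxidative cleavage of the PMB ether by DDQ should leave the enone, the methylene lactone and the alkenes untouched, and the freed C15 hydroxyl cannot form a hemiketal with C6 because it lies trans to C6 across C4=C5.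

Step 12
Reactants: 20 [(tert-butyldimethylsilyl)oxy]acetaldehyde; 21 ethyl 2-(triphenyl-λ5-phosphanylidene)propanoate
Product: 22 ethyl (2E)-4-[(tert-butyldimethylsilyl)oxy]-2-methylbut-2-enoate
Conditions: CH2Cl2, rt
Reagents that add atoms: none
Why: Wittig reaction of the stabilised α-methyl ylide gives the E-trisubstituted enoate.

Step 13
Reactants: 22 ethyl (2E)-4-[(tert-butyldimethylsilyl)oxy]-2-methylbut-2-enoate
Product: 23 (2E)-4-[(tert-butyldimethylsilyl)oxy]-2-methylbut-2-enoic acid
Conditions: LiOH, THF–H2O, rt; then 1 M HCl to pH 3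
Reagents that add atoms: lithium hydroxide, [Li+].[OH-]
Why: Saponification of the ethyl ester should proceed without loss of the primary silyl ether or of the alkene geometry.

Step 14
Reactants: 19 (3aR,5E,9E,11aS)-6-(hydroxymethyl)-10-methyl-3-methylidene-3,3a,7,8,11,11a-hexahydrocyclodeca[b]furan-2,4-dione; 23 (2E)-4-[(tert-butyldimethylsilyl)oxy]-2-methylbut-2-enoic acid
Product: 24 [(3aR,5E,9E,11aS)-10-methyl-3-methylidene-2,4-dioxo-2,3,3a,4,7,8,11,11a-octahydrocyclodeca[b]furan-6-yl]methyl (2E)-4-[(tert-butyldimethylsilyl)oxy]-2-methylbut-2-enoate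
Conditions: DCC, DMAP (cat.), CH2Cl2, 0 °C
Reagents that add atoms: none
Why: Steglich esterification acylates the only hydroxyl group present, since C6 is still a ketone and no second alcohol competes.

Step 15
Reactants: 24 [(3aR,5E,9E,11aS)-10-methyl-3-methylidene-2,4-dioxo-2,3,3a,4,7,8,11,11a-octahydrocyclodeca[b]furan-6-yl]methyl (2E)-4-[(tert-butyldimethylsilyl)oxy]-2-methylbut-2-enoate
Product: 25 [(3aS,4R,5E,9E,11aS)-4-hydroxy-10-methyl-3-methylidene-2-oxo-2,3,3a,4,7,8,11,11a-octahydrocyclodeca[b]furan-6-yl]methyl (2E)-4-[(tert-butyldimethylsilyl)oxy]-2-methylbut-2-enoate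
Conditions: (R)-2-methyl-CBS-oxazaborolidine, catecholborane, toluene, −78 °C
Reagents that add atoms: none
Why: In this Corey–Bakshi–Shibata reduction the enone C4=C5 side should act as the large group, so the (R)-catalyst should deliver hydride to the face that gives the 6R allylic alcohol under reagent control, in a 1,2-sense and without touching the methylene lactone or the esters.

Step 16
Reactants: 25 [(3aS,4R,5E,9E,11aS)-4-hydroxy-10-methyl-3-methylidene-2-oxo-2,3,3a,4,7,8,11,11a-octahydrocyclodeca[b]furan-6-yl]methyl (2E)-4-[(tert-butyldimethylsilyl)oxy]-2-methylbut-2-enoate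
Product: 26 [(3aS,4R,5E,9E,11aS)-4-hydroxy-10-methyl-3-methylidene-2-oxo-2,3,3a,4,7,8,11,11a-octahydrocyclodeca[b]furan-6-yl]methyl (2E)-4-hydroxy-2-methylbut-2-enoate
Conditions: HF·pyridine, THF–pyridine, 0 °C
Reagents that add atoms: none
Why: Buffered fluoride removes the primary silyl ether under conditions that should spare the methylene lactone and avoid base-induced translactonisation to O6.

**Compound list**

1 | ethyl 3-methylbut-2-enoate | CCOC(=O)C=C(C)C | starting material
2 | 2-(2-bromoethyl)-2-methyl-1,3-dioxolane | CC1(CCBr)OCCO1 | starting material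
3 | ethyl 4-(2-methyl-1,3-dioxolan-2-yl)-2-(prop-1-en-2-yl)butanoate (racemic) | CCOC(=O)C(CCC1(C)OCCO1)C(C)=C | intermediate
4 | ethyl 5-oxo-2-(prop-1-en-2-yl)hexanoate (racemic) | CCOC(=O)C(CCC(C)=O)C(C)=C | intermediate
5 | 4-(prop-1-en-2-yl)cyclohexane-1,3-dione (racemic) | CC(=C)C1CCC(=O)CC1=O | intermediate
6 | 3-oxo-4-(prop-1-en-2-yl)cyclohex-1-en-1-yl trifluoromethanesulfonate (racemic) | CC(=C)C1CCC(OS(=O)(=O)C(F)(F)F)=CC1=O | intermediate
7 | (tributylstannyl)methanol | CCCC[Sn](CCCC)(CCCC)CO | starting material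
8 | tributyl{[(4-methoxyphenyl)methoxy]methyl}stannane | CCCC[Sn](CCCC)(CCCC)COCc1ccc(OC)cc1 | intermediate
9 | 3-{[(4-methoxyphenyl)methoxy]methyl}-6-(prop-1-en-2-yl)cyclohex-2-en-1-one (racemic) | CC(=C)C1CCC(COCc2ccc(OC)cc2)=CC1=O | intermediate
10 | ethynylmagnesium bromide | C#C[Mg]Br | starting material
11 | rac-(1S,6S)-1-ethynyl-3-{[(4-methoxyphenyl)methoxy]methyl}-6-(prop-1-en-2-yl)cyclohex-2-en-1-ol (one enantiomer drawn) | O[C@@]1(C#C)C=C(COCc2ccc(OC)cc2)CC[C@H]1C(C)=C | intermediate
12 | potassium (5E,9E)-9-{[(4-methoxyphenyl)methoxy]methyl}-5-methylcyclodeca-1,2,5,9-tetraen-1-olate | [K+].[O-]C1=C=CC/C(C)=C/CC/C(COCc2ccc(OC)cc2)=C\1 | intermediate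
13 | (2Z,5E,9E)-9-{[(4-methoxyphenyl)methoxy]methyl}-5-methylcyclodeca-2,5,9-trien-1-one | O=C1/C=C\C/C(C)=C/CC/C(COCc2ccc(OC)cc2)=C\1 | intermediate
14 | (1S,3E,7E,10S)-4-{[(4-methoxyphenyl)methoxy]methyl}-8-methyl-11-oxabicyclo[8.1.0]undeca-3,7-dien-2-one | O=C1[C@H]2O[C@H]2C/C(C)=C/CC/C(COCc3ccc(OC)cc3)=C\1 | intermediate
15 | diprop-2-en-1-yl propanedioate | C=CCOC(=O)CC(=O)OCC=C | starting material
16 | prop-2-en-1-yl (3aR,5E,9E,11aS)-6-{[(4-methoxyphenyl)methoxy]methyl}-10-methyl-2,4-dioxo-2,3,3a,4,7,8,11,11a-octahydrocyclodeca[b]furan-3-carboxylate (C3 epimers) | C=CCOC(=O)C1C(=O)O[C@H]2C/C(C)=C/CC/C(COCc3ccc(OC)cc3)=C\C(=O)[C@H]12 | intermediate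
17 | (3aR,5E,9E,11aS)-6-{[(4-methoxyphenyl)methoxy]methyl}-10-methyl-2,4-dioxo-2,3,3a,4,7,8,11,11a-octahydrocyclodeca[b]furan-3-carboxylic acid (C3 epimers) | OC(=O)C1C(=O)O[C@H]2C/C(C)=C/CC/C(COCc3ccc(OC)cc3)=C\C(=O)[C@H]12 | intermediate
18 | (3aR,5E,9E,11aS)-6-{[(4-methoxyphenyl)methoxy]methyl}-10-methyl-3-methylidene-3,3a,7,8,11,11a-hexahydrocyclodeca[b]furan-2,4-dione | C=C1C(=O)O[C@H]2C/C(C)=C/CC/C(COCc3ccc(OC)cc3)=C\C(=O)[C@H]12 | intermediate
19 | (3aR,5E,9E,11aS)-6-(hydroxymethyl)-10-methyl-3-methylidene-3,3a,7,8,11,11a-hexahydrocyclodeca[b]furan-2,4-dione | C=C1C(=O)O[C@H]2C/C(C)=C/CC/C(CO)=C\C(=O)[C@H]12 | intermediate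
20 | [(tert-butyldimethylsilyl)oxy]acetaldehyde | CC(C)(C)[Si](C)(C)OCC=O | starting material
21 | ethyl 2-(triphenyl-λ5-phosphanylidene)propanoate | CCOC(=O)C(C)=P(c1ccccc1)(c1ccccc1)c1ccccc1 | starting material
22 | ethyl (2E)-4-[(tert-butyldimethylsilyl)oxy]-2-methylbut-2-enoate | CCOC(=O)/C(C)=C/CO[Si](C)(C)C(C)(C)C | intermediate
23 | (2E)-4-[(tert-butyldimethylsilyl)oxy]-2-methylbut-2-enoic acid | OC(=O)/C(C)=C/CO[Si](C)(C)C(C)(C)C | intermediate
24 | [(3aR,5E,9E,11aS)-10-methyl-3-methylidene-2,4-dioxo-2,3,3a,4,7,8,11,11a-octahydrocyclodeca[b]furan-6-yl]methyl (2E)-4-[(tert-butyldimethylsilyl)oxy]-2-methylbut-2-enoate | C=C1C(=O)O[C@H]2C/C(C)=C/CC/C(COC(=O)/C(C)=C/CO[Si](C)(C)C(C)(C)C)=C\C(=O)[C@H]12 | intermediate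
25 | [(3aS,4R,5E,9E,11aS)-4-hydroxy-10-methyl-3-methylidene-2-oxo-2,3,3a,4,7,8,11,11a-octahydrocyclodeca[b]furan-6-yl]methyl (2E)-4-[(tert-butyldimethylsilyl)oxy]-2-methylbut-2-enoate | C=C1C(=O)O[C@H]2C/C(C)=C/CC/C(COC(=O)/C(C)=C/CO[Si](C)(C)C(C)(C)C)=C\[C@@H](O)[C@H]12 | intermediate
26 | [(3aS,4R,5E,9E,11aS)-4-hydroxy-10-methyl-3-methylidene-2-oxo-2,3,3a,4,7,8,11,11a-octahydrocyclodeca[b]furan-6-yl]methyl (2E)-4-hydroxy-2-methylbut-2-enoate | C=C1C(=O)O[C@H]2C/C(C)=C/CC/C(COC(=O)/C(C)=C/CO)=C\[C@@H](O)[C@H]12 | target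

**Step count and risks**

Total step count: 16. Longest linear sequence: 13 steps (steps 1–3, 5–11 and 14–16).

The first of the three steps most likely to fail is step 9, the proposed new method. The malonate may add to the C6 carbonyl or attack C8 instead of C7, the β-alkoxide may open the ten-membered ring by retro-aldol cleavage before it lactonises, and C7 may epimerise. The fallback uses known chemistry only, sets out from 14 and returns to the route at 17. The epoxy ketone is opened reductively (SmI2, THF–MeOH, −90 °C) to the β-hydroxy ketone F1, which is silylated (TBSOTf, 2,6-lutidine) to the silyl ether F2. The kinetic enolate (LiHMDS, THF, −78 °C) is alkylated at C7 with allyl bromoacetate anti to the silyloxy group to give the ester F3. HF·pyridine removes the silyl group and the hydroxy ester closes to the trans-fused lactone ketone F4. Carboxylation at C11 with methoxymagnesium methyl carbonate (MeOMgOCO2Me, DMF, 120 °C) then gives 17, which is methylenated as in the second stage of step 10.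

The second is step 8. The catalyst may discriminate poorly between the enantiotopic faces of a conformationally mobile macrocyclic trienone, peroxide may compete at C4, and bond rotation in the peroxy enolate may destroy the cis relationship. The fallback sets out from 13, bypasses epoxide 14 and step 9, and returns at 17. Copper-catalysed asymmetric conjugate borylation (CuCl, NaOtBu, a chiral bisphosphine, B2pin2, MeOH, THF) places boron at C8 of the less substituted enone to give the β-boryl ketone F5. Oxidation with NaBO3·4H2O, with retention, gives the β-hydroxy ketone F1, and the sequence through F2, F3 and F4 described above then leads to 17.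

The third is step 15. The intrinsic facial bias of the macrocyclic ketone may override the catalyst, the methylene lactone may be reduced in a 1,4-sense, and the C6 alkoxide may translactonise. The fallback sets out from 24 and returns at 25. Substrate-controlled Luche reduction (NaBH4, CeCl3, MeOH, −78 °C) is used deliberately; if it gives the 6-epimeric alcohol F6, Mitsunobu inversion with formic acid (PPh3, DIAD, THF, 0 °C) gives the 6R formate F7. Mild methanolysis (KHCO3, MeOH, 0 °C) then cleaves only the formate and gives 25.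

**Further compounds**

F1 | step 9 | (2E,6E,9S)-9-hydroxy-3-{[(4-methoxyphenyl)methoxy]methyl}-7-methylcyclodeca-2,6-dien-1-one | O=C1C[C@@H](O)C/C(C)=C/CC/C(COCc2ccc(OC)cc2)=C\1
F2 | step 9 | (2E,6E,9S)-9-[(tert-butyldimethylsilyl)oxy]-3-{[(4-methoxyphenyl)methoxy]methyl}-7-methylcyclodeca-2,6-dien-1-one | O=C1C[C@@H](O[Si](C)(C)C(C)(C)C)C/C(C)=C/CC/C(COCc2ccc(OC)cc2)=C\1
F3 | step 9 | prop-2-en-1-yl [(1R,2S,4E,8E)-2-[(tert-butyldimethylsilyl)oxy]-8-{[(4-methoxyphenyl)methoxy]methyl}-4-methyl-10-oxocyclodeca-4,8-dien-1-yl]acetate | O=C1[C@H](CC(=O)OCC=C)[C@@H](O[Si](C)(C)C(C)(C)C)C/C(C)=C/CC/C(COCc2ccc(OC)cc2)=C\1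
F4 | step 9 | (3aR,5E,9E,11aS)-6-{[(4-methoxyphenyl)methoxy]methyl}-10-methyl-3,3a,7,8,11,11a-hexahydrocyclodeca[b]furan-2,4-dione | C1C(=O)O[C@H]2C/C(C)=C/CC/C(COCc3ccc(OC)cc3)=C\C(=O)[C@H]12
F5 | step 8 | (2E,6E,9S)-3-{[(4-methoxyphenyl)methoxy]methyl}-7-methyl-9-(4,4,5,5-tetramethyl-1,3,2-dioxaborolan-2-yl)cyclodeca-2,6-dien-1-one | O=C1C[C@@H](B2OC(C)(C)C(C)(C)O2)C/C(C)=C/CC/C(COCc3ccc(OC)cc3)=C\1
F6 | step 15 | [(3aS,4S,5E,9E,11aS)-4-hydroxy-10-methyl-3-methylidene-2-oxo-2,3,3a,4,7,8,11,11a-octahydrocyclodeca[b]furan-6-yl]methyl (2E)-4-[(tert-butyldimethylsilyl)oxy]-2-methylbut-2-enoate | C=C1C(=O)O[C@H]2C/C(C)=C/CC/C(COC(=O)/C(C)=C/CO[Si](C)(C)C(C)(C)C)=C\[C@H](O)[C@H]12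
F7 | step 15 | [(3aR,4R,5E,9E,11aS)-4-(formyloxy)-10-methyl-3-methylidene-2-oxo-2,3,3a,4,7,8,11,11a-octahydrocyclodeca[b]furan-6-yl]methyl (2E)-4-[(tert-butyldimethylsilyl)oxy]-2-methylbut-2-enoate | C=C1C(=O)O[C@H]2C/C(C)=C/CC/C(COC(=O)/C(C)=C/CO[Si](C)(C)C(C)(C)C)=C\[C@@H](OC=O)[C@H]12
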